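(The runs are calculated for an exercise.)

The target I reckoned through its exposure: the natural log of starting material charged over starting material left, taken here from the target reading and treated as pseudo-first-order, so that the target share is one minus exp(−exposure).

| setting | grey | violet | Sunday's | Saturday's | Monday's |
|---|---|---|---|---|---|
| starting material | 21 mM | 21 mM | 21 mM | 21 mM | 21 mM |
| second substrate | 21 mM (fed, over 4.0 h) | 84 mM (fed, over 4.0 h) | 42.0 mM (fed, over 4.0 h) | 42.0 mM (fed, over 4.0 h) | 42.0 mM (fed, over 4.0 h) |
| partner | 42 mM | 42 mM | 42.0 mM | 42.0 mM | 42.0 mM |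
| capture agent | 2.1 mM | 2.1 mM | 2.10 mM | 2.10 mM | 2.10 mM |
| free catalyst | 0.42 mM | 0.42 mM | 0.42 mM | 0.42 mM | 0.42 mM |
| temperature | 15 °C | 50 °C | 80 °C | 50 °C | 20 °C |
| remark | run made earlier | run made earlier |  |  |  |
| time |  |  | 4.0 h | 4.0 h | 4.0 h |

- grey (time / h: target / %, starting material / %): 25.0: 5.1, 94.3; 50.0: 9.1, 89.8; 72.0: 12.2, 86.8; 96.0: 15.7, 84.5; 120: 18.9, 81.2
- violet (time / h: target / %, starting material / %): 2.00: 8.9, 90.2; 6.00: 16.3, 84.8; 8.00: 18.0, 82.6; 12.0: 21.9, 79.1; 20.0: 25.2, 75.3

(standard deviation of a reading: 0.5 percentage points)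

- the best flask by amount of target, in percent of the starting material charged; "all alike" if 1.5 percentage points covers them all (Sunday's / Saturday's / Monday's / all alike)
- amount of target at the end, in percent of the starting material charged, Sunday's
- amount of target at the end, in percent of the starting material charged, Saturday's
- amount of target at the end, in percent of the starting material charged, Monday's

The early pace, meaning exposure per hour up to the first reading, was 0.00209 h⁻¹ in the grey run at 15 °C and 0.0466 h⁻¹ in the violet run at 50 °C. I read that as an activation energy of 68.6 kJ mol⁻¹, though the two runs had different feeds. That put the early pace at 0.408 h⁻¹ for Sunday's and 0.00341 h⁻¹ for Monday's.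

The violet run's pace up to its second reading was lower than up to its first, so I replaced the curve by its mean. The violet run's exposure at 4.0 h, taken midway between its readings at 2.00 h and 6.00 h, was 72.7% of its early pace times that time. With this mean share, taken over from the violet run's larger feed, I reckoned Sunday's exposure over 4.0 h at 1.19. My targets were therefore 69.5% for Sunday's, 12.7% for Saturday's, at the violet run's early pace, and 0.988% for Monday's, and I committed to Sunday's as the best flask.

The forecast also named Sunday's best, with 50%, 17% and 1.3% for Sunday's, Saturday's and Monday's, lower than mine for Sunday's and higher for the other two, and it called the Sunday's figure, in its words, “the most uncertain estimate”.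

Sunday's gave 62.8%, Saturday's 16.7% and Monday's 1.58%, so the best flask was Sunday's.

    partner + catalyst intermediate B → free catalyst + second product (k = 120 L mol⁻¹ h⁻¹, Ea = 82.0 kJ mol⁻¹)
    catalyst intermediate B + capture agent → trapped intermediate (k = 710 L mol⁻¹ h⁻¹, Ea = 71.0 kJ mol⁻¹)
    starting material + free catalyst ⇌ catalyst intermediate A (K = 120 L mol⁻¹, k = 1100 L mol⁻¹ h⁻¹, Ea = 52.0 kJ mol⁻¹, ΔH = −31.0 kJ mol⁻¹)
    partner + catalyst intermediate A → free catalyst + target (k = 3400 L mol⁻¹ h⁻¹, Ea = 64.0 kJ mol⁻¹)
    second substrate + free catalyst ⇌ catalyst intermediate B (K = 11.0 L mol⁻¹, k = 9500 L mol⁻¹ h⁻¹, Ea = 41.0 kJ mol⁻¹, ΔH = −32.0 kJ mol⁻¹)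
    (constants at 80 °C)

Sunday's target of 62.8% is an exposure of 0.989, less than my 1.19. At 4.00 h Sunday's held 59.2% of its catalyst as trapped intermediate and 26.6% as free catalyst. I then scaled my exposure by the catalyst charged for a neighbour of Sunday's with 0.10 mM of free catalyst, which gave 0.283 and a target of 24.6%. That neighbour gave 20.7%.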